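**Strategy.** The dihydrofuran ring (O1, C2, C3, C3a, C7a) is cut at O1–C7a and at C2–C3. This reveals the C=O group of methacrolein (O1 and C2, with the carbons of the later 1-formylvinyl group) and the C3–C3a–C7a unit of 5-acetyl-2-fluorobenzaldehyde. The key step is a one-pot reductive (3+2) annulation. Iridium-catalysed anti-selective acyloxyallylation with the bis(isovalerate) acylal of methacrolein joins C2 to C3 and sets both ring stereocentres. Base then moves the isovaleryl group from O1 to the C3 oxygen, where the target needs it, and the freed alkoxide displaces fluoride at C7a, which the para C5 acetyl group activates. Ketone reduction, acylation and allylic oxidation finish the synthesis.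

Key step: step 3

Assumption: the sense of induction of the (S)-SEGPHOS–iridium catalyst in step 3 is assigned by analogy with the parent acyloxyallylation of aryl aldehydes. If a model adduct shows the opposite sense, (R)-SEGPHOS is used and nothing else changes.

**Step 1**
Reactants: 1 5-bromo-2-fluorobenzaldehyde; 2 tributyl(1-ethoxyvinyl)stannane
Product: 4 5-acetyl-2-fluorobenzaldehyde, via enol ether 3 (not isolated)
Conditions: Pd(PPh3)4 (3 mol%), toluene, 100 °C; then 1 M HCl, THF, rt
Reagents that add atoms: water, O
Why: Stille coupling, in which zerovalent palladium inserts into the C–Br bond (C–F bond and aldehyde untouched) and transmetallation/reductive elimination give enol ether 3, whose mild acid hydrolysis should give the methyl ketone; no stereocenter is formed.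

**Step 2**
Reactants: 5 methacrolein (2-methylprop-2-enal); 6 isovaleric anhydride (3-methylbutanoic anhydride)
Product: 7 2-methylprop-2-ene-1,1-diyl bis(3-methylbutanoate)
Conditions: FeCl3 (anhydrous, 1 mol%), no solvent, 0 °C to rt
Reagents that add atoms: none
Why: Lewis acid-catalysed acylal formation (1,1-diacyloxylation of an aldehyde by an anhydride), the reaction type by which allylidene diacetate is made from acrolein, should give 7 at low temperature before conjugate addition or polymerisation competes; no stereocenter is formed.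

**Step 3**
Reactants: 4 5-acetyl-2-fluorobenzaldehyde; 7 2-methylprop-2-ene-1,1-diyl bis(3-methylbutanoate)
Product: 10 (2R,3S)-5-acetyl-2-(prop-1-en-2-yl)-2,3-dihydro-1-benzofuran-3-yl 3-methylbutanoate, via anti adduct 8 (not isolated), via acyl-shifted alcohol 9 (not isolated)
Conditions: [Ir(cod)Cl]2 (2.5 mol%), (S)-SEGPHOS (5 mol%), 4-cyano-3-nitrobenzoic acid (10 mol%), Cs2CO3 (20 mol%), 2-propanol (2 equiv), THF, 90 °C; then, in the same flask, Cs2CO3 (2 equiv), DMSO, 60 °C
Reagents that add atoms: none
Why: Proposed new method: the cyclometallated iridium catalyst ionises acylal 7 to a 1-acyloxy-2-methyl-π-allyl complex, 2-propanol reduces it to the nucleophilic (E)-σ-allyliridium species, and this adds through its oxygen-bearing carbon (C2) to the aldehyde carbon (C3) of 4 in a closed chair transition state to give 8; carbonate then equilibrates 8 with 9 by a 1,2-acyl shift through a cyclic orthoester anion, and the C2 alkoxide of 9 displaces fluoride at C7a by addition–elimination. The closest known reactions are the iridium-catalysed anti-(acyloxy)allylation of aryl aldehydes with allylic gem-dicarboxylates under transfer hydrogenation (shown for the unsubstituted donor, not for a 2-methyl donor and not in tandem with ring closure) and the intramolecular SNAr etherification of 4-fluoroaryl ketones. The dihydrofuran ring closes in the 5-exo-trig mode at C7a through an anionic σ-adduct that the para C5 acetyl group stabilises. C3 (S) is set by the chiral bisphosphine on iridium, which selects the aldehyde face, and C2 (R) follows from the E geometry of the σ-allyl in the chair, which gives the anti adduct and hence the 2,3-trans ring. The step needs aldehyde-over-ketone chemoselectivity, secured by the far faster addition to the formyl group, anti diastereoselectivity, secured by the chair transition state, and ring closure through the correct oxygen, secured because the C3 oxygen could only form a four-membered ring.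

**Step 4**
Reactants: 10 (2R,3S)-5-acetyl-2-(prop-1-en-2-yl)-2,3-dihydro-1-benzofuran-3-yl 3-methylbutanoate
Product: 11 (2R,3S)-5-[(1R)-1-hydroxyethyl]-2-(prop-1-en-2-yl)-2,3-dihydro-1-benzofuran-3-yl 3-methylbutanoate
Conditions: RuCl[(R,R)-TsDPEN](p-cymene) (1 mol%), HCO2H/Et3N (5:2), CH2Cl2, 28 °C
Reagents that add atoms: none
Why: Noyori–Ikariya asymmetric transfer hydrogenation, in which the (R,R)-TsDPEN ruthenium hydride delivers hydride and proton through a six-membered outer-sphere transition state with the aryl group under the η6-arene, should give the (R)-carbinol under catalyst control while the ester, the aryl ether and the 1,1-disubstituted alkene stay inert.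

**Step 5**
Reactants: 11 (2R,3S)-5-[(1R)-1-hydroxyethyl]-2-(prop-1-en-2-yl)-2,3-dihydro-1-benzofuran-3-yl 3-methylbutanoate; 6 isovaleric anhydride
Product: 12 (1R)-1-[(2R,3S)-3-[(3-methylbutanoyl)oxy]-2-(prop-1-en-2-yl)-2,3-dihydro-1-benzofuran-5-yl]ethyl 3-methylbutanoate
Conditions: Et3N (2 equiv), DMAP (10 mol%), CH2Cl2, 0 °C to rt
Reagents that add atoms: none
Why: DMAP-catalysed acylation (Steglich-type acyl transfer) of the secondary benzylic alcohol takes place at oxygen only under basic conditions, so the (R) configuration is retained and the electron-rich benzylic position is not ionised.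

**Step 6**
Reactants: 12 (1R)-1-[(2R,3S)-3-[(3-methylbutanoyl)oxy]-2-(prop-1-en-2-yl)-2,3-dihydro-1-benzofuran-5-yl]ethyl 3-methylbutanoate
Product: 13 (1R)-1-[(2R,3S)-3-[(3-methylbutanoyl)oxy]-2-(3-oxoprop-1-en-2-yl)-2,3-dihydro-1-benzofuran-5-yl]ethyl 3-methylbutanoate
Conditions: SeO2 (1.5 equiv), pyridine (0.2 equiv), 1,4-dioxane, 80 °C
Reagents that add atoms: selenium dioxide, O=[Se]=O
Why: Riley oxidation, in which the ene reaction of SeO2 at the 1,1-disubstituted alkene takes hydrogen from the methyl group (the only other allylic hydrogen, C2–H, is a hindered oxygen-bearing methine) and a [2,3]-sigmatropic shift followed by breakdown of the allylic selenium ester should give the α-methylene aldehyde with both esters and all three stereocenters untouched.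

**Compound list**
1 | 5-bromo-2-fluorobenzaldehyde | O=Cc1cc(Br)ccc1F | starting material
2 | tributyl(1-ethoxyvinyl)stannane | CCCC[Sn](CCCC)(CCCC)C(=C)OCC | starting material
3 | 5-(1-ethoxyvinyl)-2-fluorobenzaldehyde | C=C(OCC)c1ccc(F)c(C=O)c1 | intermediate
4 | 5-acetyl-2-fluorobenzaldehyde | CC(=O)c1ccc(F)c(C=O)c1 | intermediate
5 | methacrolein (2-methylprop-2-enal) | C=C(C)C=O | starting material
6 | isovaleric anhydride (3-methylbutanoic anhydride) | CC(C)CC(=O)OC(=O)CC(C)C | starting material
7 | 2-methylprop-2-ene-1,1-diyl bis(3-methylbutanoate) | C=C(C)C(OC(=O)CC(C)C)OC(=O)CC(C)C | intermediate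
8 | (1S,2R)-1-(5-acetyl-2-fluorophenyl)-1-hydroxy-3-methylbut-3-en-2-yl 3-methylbutanoate | C=C(C)[C@@H](OC(=O)CC(C)C)[C@@H](O)c1cc(C(C)=O)ccc1F | intermediate
9 | (1S,2R)-1-(5-acetyl-2-fluorophenyl)-2-hydroxy-3-methylbut-3-en-1-yl 3-methylbutanoate | C=C(C)[C@@H](O)[C@@H](OC(=O)CC(C)C)c1cc(C(C)=O)ccc1F | intermediate
10 | (2R,3S)-5-acetyl-2-(prop-1-en-2-yl)-2,3-dihydro-1-benzofuran-3-yl 3-methylbutanoate | C=C(C)[C@H]1Oc2ccc(C(C)=O)cc2[C@@H]1OC(=O)CC(C)C | intermediate
11 | (2R,3S)-5-[(1R)-1-hydroxyethyl]-2-(prop-1-en-2-yl)-2,3-dihydro-1-benzofuran-3-yl 3-methylbutanoate | C=C(C)[C@H]1Oc2ccc([C@@H](C)O)cc2[C@@H]1OC(=O)CC(C)C | intermediate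
12 | (1R)-1-[(2R,3S)-3-[(3-methylbutanoyl)oxy]-2-(prop-1-en-2-yl)-2,3-dihydro-1-benzofuran-5-yl]ethyl 3-methylbutanoate | C=C(C)[C@H]1Oc2ccc([C@@H](C)OC(=O)CC(C)C)cc2[C@@H]1OC(=O)CC(C)C | intermediate
13 | (1R)-1-[(2R,3S)-3-[(3-methylbutanoyl)oxy]-2-(3-oxoprop-1-en-2-yl)-2,3-dihydro-1-benzofuran-5-yl]ethyl 3-methylbutanoate | C=C(C=O)[C@H]1Oc2ccc([C@@H](C)OC(=O)CC(C)C)cc2[C@@H]1OC(=O)CC(C)C | target

**Totals**
Total step count: 6. Longest linear sequence: 5 steps (steps 1, 3, 4, 5, 6); step 2 is a one-step branch.

**Steps most likely to fail**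

Step 3 (Proposed new method). The 2-methyl acylal may ionise slowly. Syn/anti isomerisation of the 2-methyl-π-allyl may erode the anti selectivity. The aryl ketone may be transfer-hydrogenated too early. The acyl group may be lost instead of migrating; this last case is harmless, because the free C3 alcohol is acylated in step 5. The fallback uses known chemistry and sets out from 4. An L-proline-catalysed anti-selective enamine aldol reaction of 4 with hydroxyacetone in DMSO should form the C2–C3 bond and give (3S,4S)-4-(5-acetyl-2-fluorophenyl)-3,4-dihydroxybutan-2-one F1, with any syn isomer removed by chromatography. Cs2CO3 in DMSO at rt should then close O1–C7a by intramolecular SNAr to give 1,1'-[(2S,3S)-3-hydroxy-2,3-dihydro-1-benzofuran-2,5-diyl]di(ethan-1-one) F2. Non-basic Lombardo methylenation (Zn, CH2Br2, TiCl4, THF, 0 °C) of the more electrophilic α-oxygenated ketone should give 1-[(2R,3S)-3-hydroxy-2-(prop-1-en-2-yl)-2,3-dihydro-1-benzofuran-5-yl]ethan-1-one F3. DMAP-catalysed acylation of F3 with 6 comes back to the route at 10.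

Step 6. The ene step may show poor site selectivity, the allylic alcohol or aldehyde may be over-oxidised, or the acidic selenium species may ionise the benzylic esters. The fallback sets out from 12. Ene-type allylic chlorination of the isopropenyl group (NaOCl, CeCl3·7H2O, CH2Cl2/H2O, 0 °C) should give (1R)-1-[(2R,3S)-2-(3-chloroprop-1-en-2-yl)-3-[(3-methylbutanoyl)oxy]-2,3-dihydro-1-benzofuran-5-yl]ethyl 3-methylbutanoate F4. Kornblum oxidation of F4 (DMSO, NaHCO3, 60 °C) comes back to the route at 13.

Step 4. Hydride transfer to the electron-rich 4-alkoxyaryl ketone may be slow and facial control incomplete. The fallback sets out from 10. NaBH4 in MeOH at 0 °C should give 11 together with its carbinol epimer (2R,3S)-5-[(1S)-1-hydroxyethyl]-2-(prop-1-en-2-yl)-2,3-dihydro-1-benzofuran-3-yl 3-methylbutanoate F5. Candida antarctica lipase B with 6 in toluene should acylate only the (R)-carbinol 11 to 12. The recovered F5 is converted to the same ester 12 with inversion by a Mitsunobu reaction with 3-methylbutanoic acid (PPh3, DIAD, THF, 0 °C). Both epimers therefore come back to the route at 12.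

**Further compounds**
F1 | step 3 | (3S,4S)-4-(5-acetyl-2-fluorophenyl)-3,4-dihydroxybutan-2-one | CC(=O)[C@@H](O)[C@@H](O)c1cc(C(C)=O)ccc1F
F2 | step 3 | 1,1'-[(2S,3S)-3-hydroxy-2,3-dihydro-1-benzofuran-2,5-diyl]di(ethan-1-one) | CC(=O)[C@H]1Oc2ccc(C(C)=O)cc2[C@@H]1O
F3 | step 3 | 1-[(2R,3S)-3-hydroxy-2-(prop-1-en-2-yl)-2,3-dihydro-1-benzofuran-5-yl]ethan-1-one | C=C(C)[C@H]1Oc2ccc(C(C)=O)cc2[C@@H]1O
F4 | step 6 | (1R)-1-[(2R,3S)-2-(3-chloroprop-1-en-2-yl)-3-[(3-methylbutanoyl)oxy]-2,3-dihydro-1-benzofuran-5-yl]ethyl 3-methylbutanoate | C=C(CCl)[C@H]1Oc2ccc([C@@H](C)OC(=O)CC(C)C)cc2[C@@H]1OC(=O)CC(C)C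
F5 | step 4 | (2R,3S)-5-[(1S)-1-hydroxyethyl]-2-(prop-1-en-2-yl)-2,3-dihydro-1-benzofuran-3-yl 3-methylbutanoate | C=C(C)[C@H]1Oc2ccc([C@H](C)O)cc2[C@@H]1OC(=O)CC(C)C
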